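All runs come from a simulation with constants of no real substance; the scatter is artificial.

The closed, stirred flask is charged with solid substrate, which dissolves to starting material, and with partner. In the earlier runs starting material falls as open intermediate rises, and product follows.

| setting | winter | summer | dawn | flask |
|---|---|---|---|---|
| solid substrate | 1 M | 1 M | 2 M | 1.0 M |
| partner | 0.50 equiv | 2 equiv | 1 equiv | 1.00 equiv |
| remark | run made earlier | run made earlier | run made earlier |  |
| time |  |  |  | 20 h |

| run | time / h | solid substrate / % | starting material / % | product / % | open intermediate / % |
|---|---|---|---|---|---|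
| winter | 2.00 | 0 | 63 | 1 | 28 |
| winter | 3.00 | 1 | 39 | 2 | 41 |
| winter | 4.00 | 2 | 27 | 5 | 54 |
| winter | 6.00 | 0 | 14 | 6 | 63 |
| winter | 10.0 | 1 | 6 | 18 | 65 |
| winter | 15.0 | 0 | 3 | 28 | 57 |
| winter | 25.0 | 0 | 1 | 39 | 54 |
| summer | 3.00 | 0 | 41 | 5 | 43 |
| summer | 6.00 | 0 | 17 | 22 | 46 |
| summer | 10.0 | 0 | 6 | 48 | 36 |
| summer | 15.0 | 0 | 2 | 66 | 18 |
| summer | 20.0 | 0 | 0 | 81 | 13 |
| summer | 25.0 | 1 | 2 | 88 | 6 |
| dawn | 2.00 | 47 | 33 | 0 | 16 |
| dawn | 6.00 | 2 | 34 | 15 | 40 |
| dawn | 12.0 | 3 | 4 | 45 | 39 |
| dawn | 15.0 | 1 | 1 | 49 | 27 |
| dawn | 25.0 | 2 | 4 | 71 | 17 |

(each reading ± 2 percentage points)

- as a solid, counted per litre of solution: solid substrate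
- at the start none of the solid substrate is in solution
- starting material means what is dissolved; the solid is not counted in it
- a reading or a percentage of starting material is of its free form alone

- where most of what was charged as solid substrate, at 20 h is found (product / open intermediate / starting material)
- the largest share itself, whichever of these holds it, in percent of the solid substrate charged

Turned round, the question is what open intermediate would need in order to lead at 20 h. Both shares come out of one charge, so product would have to stay under half of it. The summer run reads 6% starting material at 10.0 h, so this reckoning treats the early steps as over from there on and takes the coupling as second order, one partner per open intermediate. The integrated law for the partner excess of the summer run, applied to its product readings at 10.0 h and 25.0 h, reads a rate constant of 0.0774 M⁻¹ h⁻¹ and a lag of 5.10 h, both with the scatter of those readings.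

Taking both over from the summer run, the flask stands at 1.15 on the coupling clock, rate constant times charge times hours past the lag, a second-order Damköhler number. At equal charges, with the whole charge counted as open intermediate or product, this reckoning makes the product share the clock over one plus the clock, so open intermediate needs a clock under 1. This flask is above that, and its product share reckons to 53.6%.

The forecast names product at 54%, within 46% to 62%, noting: “The winter run stalls toward 50%, consistent with 1:1 consumption of partner”. Its rate constant from the winter and summer runs is about 0.10 to 0.12 per M per hour, where this reckoning has 0.0774 M⁻¹ h⁻¹.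

At 20 h the flask holds most as product, 56.3%.

    open intermediate + second intermediate → product (k = 0.00340 M⁻¹ min⁻¹)
    partner → second intermediate (k = 0.00170 min⁻¹)
    starting material → open intermediate (k = 0.00470 min⁻¹)
    starting material ⇌ dormant form (K = 1.10, k = 0.00160 min⁻¹)
    solid substrate ⇌ starting material, rate k5*(cs5 - [starting material]) while solid is left; crystals form when [starting material] > cs5 (solubility = 0.730 M, k = 0.0460 min⁻¹)

The clock's share lies 2.7 percentage points below the product found, although the flask also holds 8.56% as dormant form and 0.307 M of second intermediate. The same flask read at 12 h has a clock of 0.534, under 1, which reckons to a product share of 34.8%. That neighbour holds 34.7% product, and open intermediate leads with 46.8%.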